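## Analysis of the target

Target 60 (C60H42O35) is a linear phlorotannin-type decamer: ten benzene rings, lettered A to J from the 2,4,6-trihydroxyphenyl end, are joined by nine diaryl ether oxygens and carry twenty-six free phenolic hydroxyls. Ring A is a phloroglucinol etherified at C1, rings B, D, F and H are 1,4-dioxygenated with hydroxyls at C3 and C5 on either side of the C4 oxygen, and ring J is a 3,4,5-trihydroxyphenyl ether. Rings C, E, G and I carry five oxygens on adjacent carbons (ether oxygens at C1 and C2, hydroxyls at C3 to C5) and a single C–H at C6. The molecule has no stereocentre and no other element of chirality, so no stereochemical relationship has to be set. The free polyphenol, with its pyrogallol and hydroxyquinol arrays, is readily oxidised by air, so every hydroxyl should stay masked until one final reductive unveiling. The difficulty lies in the nine ether links: the oxygens on A C1, on C4 of rings B, D, F, H and on C2 of rings C, E, G, I are each flanked by two ortho oxygen substituents on electron-rich rings, and the same two-ring motif recurs four times. The strategy rests on rings C, E, G and I: C2 to C5 with their four oxygens map onto a squarate, and C6–H together with C1 and its ether oxygen map onto a vinyl ether of the preceding ring, so each of these rings can be grown from the C4 oxygen of ring B (D, F, H) instead of being coupled to it.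

## Retrosynthetic reasoning

All O–H bonds are unveiled last. Target 60 is traced to decamer 59, in which twenty-five oxygens are benzyl ethers, and 59 to its methoxymethyl ether 58. One persistent protecting group that leaves by hydrogenolysis keeps the oxidation-prone polyphenol out of every earlier step. The acetal on ring J C4 is there only because ring J comes from the same aryl block as rings B, D, F and H.

The ether between the ring I C2 oxygen and ring J C1 of 58 is cut on the ring J side, giving nonamer phenol 57 and aryl triflate 12. Ring J C1 has two ortho hydrogens, whereas the oxygen on ring I is flanked twice, so the carbon electrophile is placed on the open ring and the crowded oxygen keeps its own carbon. The forward reaction, a metal-catalysed C–O coupling, has to insert at the unhindered carbon of 12 and accept a hindered phenoxide. Triflate 12 is a stable block that is purified once and then serves rings B, D, F, H and J alike.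

Nonamer 57 is taken apart in four identical two-ring cycles (57 to 46, 35, 24 and finally phenol 6). In each cycle the pentaoxygenated ring is removed as described next for 24, and the ether to the B-type ring before it is cut as above, with triflate 12 as the partner again.

In 24 the C5 benzyl ether is removed to give hydroquinone 23. Ring C of 23 is then opened between C1 and C2, through dienone 22, to dienylketene 21, and 21 is closed to the four-membered ring of alkenyl carbinol 20. The cut is made here and not at the ether between ring B C4 and ring C C1 because that oxygen is the most hindered in the molecule; in 20 it is simply the enol-ether oxygen of a phenol. What is gained is that the hindered ether and the complete oxygen pattern of ring C come from connectivity alone. The forward reaction has to open the cyclobutenone with the hydroxyl turning outward and to close the six-membered ring onto the aryloxy-bearing vinyl carbon.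

Carbinol 20 is traced to alkyne 19 by cis-semireduction. Alkyne 19 is cut between the carbinol carbon and the alkyne into squarate 2 and lithium acetylide 18. Acetylide 18 comes through chloroalkyne 17 from dichlorovinyl ether 16, that is from phenol 14 and trichloroethylene 15, which supplies C6 and C1 of ring C. Each of these steps is a standard operation, so the risk is left in the ring expansion.

Phenol 14 is the acetal-free form of 13, whose ether between the ring A C1 oxygen and ring B C1 is cut, again on the unhindered side, into phenol 6 and triflate 12.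

The blocks are simple. Triflate 12 comes from phenol 11, and 11 from aldehyde 9 through formate 10 by exchange of formyl for hydroxyl. Aldehyde 9 comes from 7 through 8; the higher acidity of the hydroxyl para to the formyl group distinguishes O4 from O3 and O5. Phenol 6 comes from 3 via 4 and formate 5 by the same formyl-to-hydroxyl exchange, and squarate 2 from squaric acid 1.

## Alternatives that were turned down

Alternative 1: The ether oxygens on ring I C1 and ring J C1 are traced to the ester links of the didepside A1, and the forward key step is a double decarbonylation. Ni(cod)2 with 3,4-bis(dicyclohexylphosphino)thiophene would insert zerovalent nickel into each acyl C–O bond, lose CO and reductively eliminate the diaryl ether, giving the H–I–J trimer ether A2.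
- For it: esters are far easier to make than hindered diaryl ethers, two ethers form in one step, and the approach is more convergent than the chosen route.
- Against it: decarbonylative etherification is established mainly for azine carboxylates. Here two electron-rich, ortho-oxygenated benzoates would have to react in one molecule at high temperature, with benzyl and diaryl ethers present that low-valent nickel can also cleave.
- Against it: each ring still needs its own carboxyl handle, and the ester left on ring H would have to be turned into an oxygen before the chain could grow.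
- Comparison: alternative 1 is stronger on convergence. The chosen route offers a metal-free thermal key step that also builds the pentaoxygenated ring, which alternative 1 has to obtain separately.

Alternative 2: Every ether is traced to an SNAr reaction at a carbon flanked by formyl groups, and eighteen hydroxyls are traced to those formyl groups. The forward key step is the mCPBA oxidation of polyaldehyde A3, by aryl migration at all eighteen sites, to the octadeca-formate A4.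
- For it: SNAr is insensitive to hindrance at the electrophilic carbon, the activating group is used twice, and the route would be much shorter than the thirty-eight steps proposed here. On step count and convergence it is clearly stronger.
- Against it: eighteen oxidations must all proceed with aryl migration on one molecule. The rings carrying two formyl groups are electron-poor at the start, where hydride migration to carboxylic acids competes, and as formates accumulate the rings become oxidisable by peracid.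
- Against it: any single failure gives a mixture that can hardly be separated at this size, and the formyl-bearing phenols are weak nucleophiles in the later SNAr steps.
- Comparison: the chosen route keeps every oxygen as a benzyl ether from the start and never exposes an electron-rich oligomer to an oxidant, so each intermediate is a single, purifiable compound.

Alternative 3: Ring A is traced to the triketide ester A5, and the forward key step is a base-mediated Claisen cyclisation between C6 and the ester carbon, followed by enolisation to the A–B–C trimer A6 with a free phloroglucinol ring.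
- For it: it is biomimetic, and it makes the hindered ether on ring A C1 as a simple aryloxymethyl ketone before the ring exists. That is the same idea as in the chosen route, and on this point the two are equal.
- Against it: it spends the key step on the one ring that can be bought with the right oxygen pattern, and it presupposes the B–C part with its pentaoxygenated ring.
- Against it: the C6 carbon must react in the presence of two more acidic methylenes, cyclisation through oxygen to a hydroxypyranone competes, and A6 carries a free, C-nucleophilic phloroglucinol that must be protected again.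
- Comparison: the chosen route applies the same idea four times, to the rings that are actually hard to make.

Key step: step 13

## Remarks before the steps

- Assumption: where an intermediate has a stereocentre (the carbinol carbon of the cyclobutenones, C6 of the transient cyclohexadienones) it is racemic; these centres vanish on aromatisation and the target is achiral.
- Assumption: 3,4,5-trihydroxybenzaldehyde (7) is taken as the commercial source of rings B, D, F, H and J, because its formyl group can be exchanged for hydroxyl in one operation.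
- Notation: Bn = benzyl, MOM = methoxymethyl, Tf = trifluoromethanesulfonyl. "Bn-[A–…–X]" is the chain of rings A to X in which every oxygen that is neither a link between rings nor named otherwise is a benzyl ether.
- Ring numbering: in rings B, D, F, H and J, C1 bears the oxygen to the preceding ring, C3 and C5 the flanking oxygens and C4 the oxygen to the following ring. In rings C, E, G and I, C1 bears the oxygen to the preceding ring, C2 the oxygen to the following ring, C3 to C5 the other oxygens and C6 the hydrogen.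
- Steps 20, 27 and 34 repeat the key step for rings E, G and I.

## Route

Step 1
Reactants: 1 squaric acid
Product: 2 dibenzyl squarate (3,4-bis(benzyloxy)cyclobut-3-ene-1,2-dione)
Conditions: BnOH (4 equiv), toluene, reflux, Dean–Stark
Reagents that add atoms: benzyl alcohol, OCc1ccccc1
Why: Squaric acid is a strong vinylogous acid and should esterify with a primary alcohol under azeotropic removal of water without added catalyst (Fischer-type esterification, the usual access to dialkyl squarates).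

Step 2
Reactants: 3 2,4,6-trihydroxybenzaldehyde
Product: 4 2,4,6-tris(benzyloxy)benzaldehyde
Conditions: BnBr (3.6 equiv), K2CO3, DMF, 60 °C
Reagents that add atoms: benzyl bromide, BrCc1ccccc1
Why: Williamson ether synthesis; the formyl group lowers the nucleophilicity of the ring carbons and should suppress C-benzylation, and warming with excess bromide should overcome the chelation of the two ortho hydroxyls.

Step 3
Reactants: 4 2,4,6-tris(benzyloxy)benzaldehyde
Product: 6 2,4,6-tris(benzyloxy)phenol, via aryl formate 5 (not isolated)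
Conditions: mCPBA, CH2Cl2, 0 °C to rt; NaHCO3 wash; then K2CO3 (cat.), MeOH, rt
Reagents that add atoms: 3-chloroperbenzoic acid, OOC(=O)c1cccc(Cl)c1
Why: Baeyer–Villiger (Dakin-type) oxidation; the electron-rich, doubly ortho-oxygenated aryl group should migrate in preference to hydride, and the formate is cleaved by base-catalysed methanolysis.

Step 4
Reactants: 7 3,4,5-trihydroxybenzaldehyde
Product: 8 3,5-dihydroxy-4-(methoxymethoxy)benzaldehyde
Conditions: MOMCl (1.0 equiv), K2CO3 (1.0 equiv), acetone, 0 °C to rt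
Reagents that add atoms: chloromethyl methyl ether, COCCl
Why: The hydroxyl para to the formyl group is the most acidic (a vinylogous carboxylic acid), so one equivalent of weak base should form only its phenoxide, which is alkylated (Williamson-type O-alkylation, as in the 4-O-selective protection of 3,4-dihydroxybenzaldehyde).

Step 5
Reactants: 8 3,5-dihydroxy-4-(methoxymethoxy)benzaldehyde
Product: 9 3,5-bis(benzyloxy)-4-(methoxymethoxy)benzaldehyde
Conditions: BnBr (2.4 equiv), K2CO3, DMF, rt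
Reagents that add atoms: benzyl bromide, BrCc1ccccc1
Why: Williamson ether synthesis of the two remaining phenols; the acetal is stable to base.

Step 6
Reactants: 9 3,5-bis(benzyloxy)-4-(methoxymethoxy)benzaldehyde
Product: 11 3,5-bis(benzyloxy)-4-(methoxymethoxy)phenol, via aryl formate 10 (not isolated)
Conditions: mCPBA, NaHCO3, CH2Cl2, 0 °C to rt; then K2CO3 (cat.), MeOH, rt
Reagents that add atoms: 3-chloroperbenzoic acid, OOC(=O)c1cccc(Cl)c1
Why: Baeyer–Villiger (Dakin-type) oxidation with aryl migration, supported by the para alkoxy group as in other 3,4,5-trialkoxybenzaldehydes; the buffered peracid should leave the acetal intact.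

Step 7
Reactants: 11 3,5-bis(benzyloxy)-4-(methoxymethoxy)phenol
Product: 12 3,5-bis(benzyloxy)-4-(methoxymethoxy)phenyl trifluoromethanesulfonate
Conditions: Tf2O (1.2 equiv), 30% aq K3PO4, toluene, 0 °C to rt
Reagents that add atoms: trifluoromethanesulfonic anhydride, FC(F)(F)S(=O)(=O)OS(=O)(=O)C(F)(F)F
Why: O-Sulfonylation of the phenoxide by Tf2O under two-phase conditions, a standard aryl triflate synthesis; the phenol has two ortho hydrogens and should react fast, and the aqueous phosphate keeps the acetal away from triflic acid.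

Step 8
Reactants: 6 2,4,6-tris(benzyloxy)phenol; 12 aryl triflate
Product: 13 1,3-bis(benzyloxy)-2-(methoxymethoxy)-5-[2,4,6-tris(benzyloxy)phenoxy]benzene (Bn-[A–B] methoxymethyl ether)
Conditions: Pd(OAc)2 (5 mol %), 2-(di-tert-butylphosphino)-2',4',6'-triisopropylbiphenyl (7.5 mol %), K3PO4 (2 equiv), toluene, 100 °C, Ar
Reagents that add atoms: none
Why: Palladium-catalysed C–O cross-coupling of an aryl triflate with a phenol (Buchwald–Hartwig-type diaryl ether synthesis): zerovalent palladium inserts into the C–OTf bond at ring B C1, which has two ortho hydrogens, the phenoxide replaces triflate on divalent palladium, and the bulky biarylphosphine together with the bulky phenoxide drives the reductive elimination. All the hindrance lies on the phenol oxygen, the partner on which such ligands tolerate ortho substituents.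

Step 9
Reactants: 13 Bn-[A–B] methoxymethyl ether
Product: 14 2,6-bis(benzyloxy)-4-[2,4,6-tris(benzyloxy)phenoxy]phenol (Bn-[A–B] phenol)
Conditions: HCl (3 M aq), MeOH/THF, 50 °C
Reagents that add atoms: none
Why: Acid-catalysed acetal cleavage by methanolysis; benzyl and diaryl ethers are inert under these conditions.

Step 10
Reactants: 14 Bn-[A–B] phenol; 15 trichloroethylene
Product: 16 1,3-bis(benzyloxy)-2-{[(E)-1,2-dichloroethenyl]oxy}-5-[2,4,6-tris(benzyloxy)phenoxy]benzene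
Conditions: K2CO3, DMF, 70 °C
Reagents that add atoms: none
Why: The base converts 15 into dichloroacetylene in the flask, which is consumed at once; anti addition of the phenoxide followed by protonation gives the (E)-1,2-dichlorovinyl ether, a known reaction of phenols and alcohols.

Step 11
Reactants: 16 dichlorovinyl ether; 2 dibenzyl squarate
Product: 19 2,3-bis(benzyloxy)-4-({2,6-bis(benzyloxy)-4-[2,4,6-tris(benzyloxy)phenoxy]phenoxy}ethynyl)-4-hydroxycyclobut-2-en-1-one (racemic), via chloroethynyl ether 17 (not isolated), via lithium acetylide 18 (not isolated)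
Conditions: n-BuLi (2.05 equiv), THF, −78 to −40 °C; then added to 2 (1.5 equiv), THF, −78 °C; aq NH4Cl, −78 °C
Reagents that add atoms: none
Why: n-BuLi removes the vinyl hydrogen and loss of LiCl gives chloroethynyl ether 17, which the second equivalent converts into acetylide 18 by chlorine–lithium exchange. 1,2-Addition of alkynyllithiums to one carbonyl of a dialkyl squarate is the standard entry to 4-alkynyl-4-hydroxycyclobutenones. The carbinol centre forms as a racemate and is lost in step 13.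

Step 12
Reactants: 19 alkynyl carbinol
Product: 20 2,3-bis(benzyloxy)-4-[(Z)-2-{2,6-bis(benzyloxy)-4-[2,4,6-tris(benzyloxy)phenoxy]phenoxy}ethenyl]-4-hydroxycyclobut-2-en-1-one (racemic)
Conditions: H2 (1 atm), Pd/CaCO3 poisoned with Pb(OAc)2, quinoline, EtOAc, rt
Reagents that add atoms: none
Why: Syn semihydrogenation of the alkynyl ether on the poisoned palladium surface (Lindlar-type reduction) should give the Z enol ether; benzyl ethers and the tetrasubstituted ring double bond are not reduced at one atmosphere with quinoline present.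

Step 13
Reactants: 20 (Z)-aryloxyvinyl carbinol
Product: 23 2,3-bis(benzyloxy)-5-{2,6-bis(benzyloxy)-4-[2,4,6-tris(benzyloxy)phenoxy]phenoxy}benzene-1,4-diol (Bn-[A–B–C] hydroquinone; free OH on ring C C2 and C5), via dienylketene 21 (not isolated), via cyclohexadienone 22 (not isolated)
Conditions: toluene (degassed), 110 °C, Ar
Reagents that add atoms: none
Why: Heating opens the cyclobutenone by a conrotatory 4π electrocyclic reaction; the donor hydroxyl on the carbinol carbon rotates outward, which turns the aryloxyvinyl group toward the ketene and gives dienylketene 21 with ketene and vinyl group cis on the central double bond. A disrotatory 6π electrocyclisation then joins the ketene carbon to the aryloxy-bearing vinyl carbon, which forms the C1–C2 bond of ring C and closes the six-membered ring as cyclohexadienone 22; enolisation gives the aromatic hydroquinone 23. The closest known reaction type is the thermal ring expansion of squarate-derived 4-alkenyl-4-hydroxycyclobutenones to hydroquinones (Moore rearrangement). Ring C is thus closed in the 6π-electrocyclic mode between a ketene terminus and an enol-ether terminus, and aromatisation makes the closure irreversible. No stereocentre is created: the carbinol centre of 20 and the sp3 carbon of 22 both disappear. The step needs outward rotation of the hydroxyl, since inward rotation would lead to a butenolide by attack of the hydroxyl on the ketene; the strong outward preference of donor substituents in cyclobutene openings should secure this. It also needs closure with the aryloxy group on the inside of the triene, which should be tolerated because the other terminus is a linear, unencumbered ketene carbon and the enol ether is the electron-rich partner of the electrophilic ketene. The positions of all oxygens follow from connectivity: the squarate supplies C2 to C5 with four oxygens, and the vinyl ether supplies C6–H and C1 with the ring B oxygen.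

Step 14
Reactants: 23 Bn-[A–B–C] hydroquinone
Product: 24 2,3,4-tris(benzyloxy)-6-{2,6-bis(benzyloxy)-4-[2,4,6-tris(benzyloxy)phenoxy]phenoxy}phenol (Bn-[A–B–C] phenol; free OH on ring C C2)
Conditions: BnBr (1.0 equiv), K2CO3, DMF, 0 °C, Ar
Reagents that add atoms: benzyl bromide, BrCc1ccccc1
Why: Williamson mono-alkylation; the C5 hydroxyl has one ortho substituent, whereas the C2 hydroxyl lies between a benzyloxy group and the 2,6-bis(benzyloxy)aryloxy group, so one equivalent of bromide at low temperature should react at O5.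

Step 15
Reactants: 24 Bn-[A–B–C] phenol; 12 aryl triflate
Product: 25 Bn-[A–B–C–D] methoxymethyl ether (OMOM on ring D C4)
Conditions: Pd(OAc)2 (5 mol %), 2-(di-tert-butylphosphino)-2',4',6'-triisopropylbiphenyl (7.5 mol %), K3PO4 (2 equiv), toluene, 100 °C, Ar
Reagents that add atoms: none
Why: Palladium-catalysed C–O coupling as in step 8; the doubly flanked C2 phenoxide of ring C is joined to the unhindered C1 of triflate 12, so the new ether is formed at the open carbon and not at the crowded one.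

Step 16
Reactants: 25 Bn-[A–B–C–D] methoxymethyl ether
Product: 26 Bn-[A–B–C–D] phenol (free OH on ring D C4)
Conditions: HCl (3 M aq), MeOH/THF, 50 °C
Reagents that add atoms: none
Why: Acid-catalysed acetal methanolysis as in step 9.

Step 17
Reactants: 26 Bn-[A–B–C–D] phenol; 15 trichloroethylene
Product: 27 Bn-[A–B–C–D] (E)-1,2-dichlorovinyl ether (on O4 of ring D)
Conditions: K2CO3, DMF, 70 °C
Reagents that add atoms: none
Why: Anti addition of the phenoxide to dichloroacetylene generated in the flask, as in step 10.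

Step 18
Reactants: 27 dichlorovinyl ether; 2 dibenzyl squarate
Product: 30 2,3-bis(benzyloxy)-4-hydroxy-4-[(Bn-[A–B–C–D]-oxy)ethynyl]cyclobut-2-en-1-one (racemic; oxygen on ring D C4), via chloroethynyl ether 28 (not isolated), via lithium acetylide 29 (not isolated)
Conditions: n-BuLi (2.05 equiv), THF, −78 to −40 °C; then added to 2 (1.5 equiv), THF, −78 °C; aq NH4Cl, −78 °C
Reagents that add atoms: none
Why: Dehydrochlorination and chlorine–lithium exchange to the lithium aryloxyacetylide, then 1,2-addition to the squarate carbonyl, as in step 11.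

Step 19
Reactants: 30 alkynyl carbinol
Product: 31 2,3-bis(benzyloxy)-4-hydroxy-4-[(Z)-2-(Bn-[A–B–C–D]-oxy)ethenyl]cyclobut-2-en-1-one (racemic)
Conditions: H2 (1 atm), Pd/CaCO3 poisoned with Pb(OAc)2, quinoline, EtOAc/toluene, rt
Reagents that add atoms: none
Why: Lindlar-type syn semihydrogenation as in step 12.

Step 20
Reactants: 31 (Z)-aryloxyvinyl carbinol
Product: 34 Bn-[A–B–C–D–E] hydroquinone (free OH on ring E C2 and C5), via dienylketene 32 (not isolated), via cyclohexadienone 33 (not isolated)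
Conditions: toluene (degassed), 110 °C, Ar
Reagents that add atoms: none
Why: Moore-type ring expansion as in step 13 (4π opening with the hydroxyl outward, 6π closure, enolisation); it forms the C1–C2 bond of ring E and closes that ring.

Step 21
Reactants: 34 Bn-[A–B–C–D–E] hydroquinone
Product: 35 Bn-[A–B–C–D–E] phenol (free OH on ring E C2)
Conditions: BnBr (1.0 equiv), K2CO3, DMF, 0 °C, Ar
Reagents that add atoms: benzyl bromide, BrCc1ccccc1
Why: Williamson mono-alkylation of the less hindered C5 hydroxyl, as in step 14.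

Step 22
Reactants: 35 Bn-[A–B–C–D–E] phenol; 12 aryl triflate
Product: 36 Bn-[A–B–C–D–E–F] methoxymethyl ether (OMOM on ring F C4)
Conditions: Pd(OAc)2 (5 mol %), 2-(di-tert-butylphosphino)-2',4',6'-triisopropylbiphenyl (7.5 mol %), K3PO4 (2 equiv), toluene, 100 °C, Ar
Reagents that add atoms: none
Why: Palladium-catalysed C–O coupling of the hindered phenoxide with the unhindered C1 of triflate 12, as in step 15.

Step 23
Reactants: 36 Bn-[A–B–C–D–E–F] methoxymethyl ether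
Product: 37 Bn-[A–B–C–D–E–F] phenol (free OH on ring F C4)
Conditions: HCl (3 M aq), MeOH/THF, 50 °C
Reagents that add atoms: none
Why: Acid-catalysed acetal methanolysis as in step 9.

Step 24
Reactants: 37 Bn-[A–B–C–D–E–F] phenol; 15 trichloroethylene
Product: 38 Bn-[A–B–C–D–E–F] (E)-1,2-dichlorovinyl ether (on O4 of ring F)
Conditions: K2CO3, DMF, 70 °C
Reagents that add atoms: none
Why: Anti addition of the phenoxide to dichloroacetylene generated in the flask, as in step 10.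

Step 25
Reactants: 38 dichlorovinyl ether; 2 dibenzyl squarate
Product: 41 2,3-bis(benzyloxy)-4-hydroxy-4-[(Bn-[A–B–C–D–E–F]-oxy)ethynyl]cyclobut-2-en-1-one (racemic; oxygen on ring F C4), via chloroethynyl ether 39 (not isolated), via lithium acetylide 40 (not isolated)
Conditions: n-BuLi (2.05 equiv), THF, −78 to −40 °C; then added to 2 (1.5 equiv), THF, −78 °C; aq NH4Cl, −78 °C
Reagents that add atoms: none
Why: Lithium aryloxyacetylide formation and 1,2-addition to the squarate carbonyl, as in step 11.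

Step 26
Reactants: 41 alkynyl carbinol
Product: 42 2,3-bis(benzyloxy)-4-hydroxy-4-[(Z)-2-(Bn-[A–B–C–D–E–F]-oxy)ethenyl]cyclobut-2-en-1-one (racemic)
Conditions: H2 (1 atm), Pd/CaCO3 poisoned with Pb(OAc)2, quinoline, EtOAc/toluene, rt
Reagents that add atoms: none
Why: Lindlar-type syn semihydrogenation as in step 12.

Step 27
Reactants: 42 (Z)-aryloxyvinyl carbinol
Product: 45 Bn-[A–B–C–D–E–F–G] hydroquinone (free OH on ring G C2 and C5), via dienylketene 43 (not isolated), via cyclohexadienone 44 (not isolated)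
Conditions: toluene (degassed), 110 °C, Ar
Reagents that add atoms: none
Why: Moore-type ring expansion as in step 13; it forms the C1–C2 bond of ring G and closes that ring.

Step 28
Reactants: 45 Bn-[A–B–C–D–E–F–G] hydroquinone
Product: 46 Bn-[A–B–C–D–E–F–G] phenol (free OH on ring G C2)
Conditions: BnBr (1.0 equiv), K2CO3, DMF, 0 °C, Ar
Reagents that add atoms: benzyl bromide, BrCc1ccccc1
Why: Williamson mono-alkylation of the less hindered C5 hydroxyl, as in step 14.

Step 29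
Reactants: 46 Bn-[A–B–C–D–E–F–G] phenol; 12 aryl triflate
Product: 47 Bn-[A–B–C–D–E–F–G–H] methoxymethyl ether (OMOM on ring H C4)
Conditions: Pd(OAc)2 (5 mol %), 2-(di-tert-butylphosphino)-2',4',6'-triisopropylbiphenyl (7.5 mol %), K3PO4 (2 equiv), toluene, 100 °C, Ar
Reagents that add atoms: none
Why: Palladium-catalysed C–O coupling of the hindered phenoxide with the unhindered C1 of triflate 12, as in step 15.

Step 30
Reactants: 47 Bn-[A–B–C–D–E–F–G–H] methoxymethyl ether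
Product: 48 Bn-[A–B–C–D–E–F–G–H] phenol (free OH on ring H C4)
Conditions: HCl (3 M aq), MeOH/THF, 50 °C
Reagents that add atoms: none
Why: Acid-catalysed acetal methanolysis as in step 9.

Step 31
Reactants: 48 Bn-[A–B–C–D–E–F–G–H] phenol; 15 trichloroethylene
Product: 49 Bn-[A–B–C–D–E–F–G–H] (E)-1,2-dichlorovinyl ether (on O4 of ring H)
Conditions: K2CO3, DMF, 70 °C
Reagents that add atoms: none
Why: Anti addition of the phenoxide to dichloroacetylene generated in the flask, as in step 10.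

Step 32
Reactants: 49 dichlorovinyl ether; 2 dibenzyl squarate
Product: 52 2,3-bis(benzyloxy)-4-hydroxy-4-[(Bn-[A–B–C–D–E–F–G–H]-oxy)ethynyl]cyclobut-2-en-1-one (racemic; oxygen on ring H C4), via chloroethynyl ether 50 (not isolated), via lithium acetylide 51 (not isolated)
Conditions: n-BuLi (2.05 equiv), THF, −78 to −40 °C; then added to 2 (1.5 equiv), THF, −78 °C; aq NH4Cl, −78 °C
Reagents that add atoms: none
Why: Lithium aryloxyacetylide formation and 1,2-addition to the squarate carbonyl, as in step 11.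

Step 33
Reactants: 52 alkynyl carbinol
Product: 53 2,3-bis(benzyloxy)-4-hydroxy-4-[(Z)-2-(Bn-[A–B–C–D–E–F–G–H]-oxy)ethenyl]cyclobut-2-en-1-one (racemic)
Conditions: H2 (1 atm), Pd/CaCO3 poisoned with Pb(OAc)2, quinoline, EtOAc/toluene, rt
Reagents that add atoms: none
Why: Lindlar-type syn semihydrogenation as in step 12.

Step 34
Reactants: 53 (Z)-aryloxyvinyl carbinol
Product: 56 Bn-[A–B–C–D–E–F–G–H–I] hydroquinone (free OH on ring I C2 and C5), via dienylketene 54 (not isolated), via cyclohexadienone 55 (not isolated)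
Conditions: toluene (degassed), 110 °C, Ar
Reagents that add atoms: none
Why: Moore-type ring expansion as in step 13; it forms the C1–C2 bond of ring I and closes that ring.

Step 35
Reactants: 56 Bn-[A–B–C–D–E–F–G–H–I] hydroquinone
Product: 57 Bn-[A–B–C–D–E–F–G–H–I] phenol (free OH on ring I C2)
Conditions: BnBr (1.0 equiv), K2CO3, DMF, 0 °C, Ar
Reagents that add atoms: benzyl bromide, BrCc1ccccc1
Why: Williamson mono-alkylation of the less hindered C5 hydroxyl, as in step 14.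

Step 36
Reactants: 57 Bn-[A–B–C–D–E–F–G–H–I] phenol; 12 aryl triflate
Product: 58 Bn-[A–B–C–D–E–F–G–H–I–J] methoxymethyl ether (OMOM on ring J C4; twenty-five benzyl ethers)
Conditions: Pd(OAc)2 (5 mol %), 2-(di-tert-butylphosphino)-2',4',6'-triisopropylbiphenyl (7.5 mol %), K3PO4 (2 equiv), toluene, 100 °C, Ar
Reagents that add atoms: none
Why: Palladium-catalysed C–O coupling as in step 15; the same aryl block that served rings B, D, F and H now delivers ring J.

Step 37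
Reactants: 58 decamer methoxymethyl ether
Product: 59 Bn-[A–B–C–D–E–F–G–H–I–J] phenol (free OH on ring J C4; twenty-five benzyl ethers)
Conditions: HCl (3 M aq), MeOH/THF, 50 °C
Reagents that add atoms: none
Why: Acid-catalysed acetal methanolysis as in step 9, carried out while the molecule is still lipophilic and can be purified.

Step 38
Reactants: 59 decamer phenol
Product: 60 target decamer (CNP0255890.0)
Conditions: H2 (1 atm), Pd(OH)2/C, THF/MeOH, rt; filtration and evaporation under Ar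
Reagents that add atoms: none
Why: Catalytic hydrogenolysis of the twenty-five aryl benzyl ethers; diaryl ethers and the aromatic rings are not attacked under these mild conditions, and the only by-product is volatile.

## Compound list

1 | squaric acid | OC1=C(O)C(=O)C1=O | starting material
2 | dibenzyl squarate | O=C1C(=O)C(OCc9ccccc9)=C1OCc9ccccc9 | intermediate
3 | 2,4,6-trihydroxybenzaldehyde | O=Cc1c(O)cc(O)cc1O | starting material
4 | 2,4,6-tris(benzyloxy)benzaldehyde | O=Cc1c(OCc9ccccc9)cc(OCc9ccccc9)cc1OCc9ccccc9 | intermediate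
5 | 2,4,6-tris(benzyloxy)phenyl formate | O=COc1c(OCc9ccccc9)cc(OCc9ccccc9)cc1OCc9ccccc9 | intermediate
6 | 2,4,6-tris(benzyloxy)phenol | c1(OCc9ccccc9)cc(OCc9ccccc9)cc(OCc9ccccc9)c1O | intermediate
7 | 3,4,5-trihydroxybenzaldehyde | O=Cc1cc(O)c(O)c(O)c1 | starting material
8 | 3,5-dihydroxy-4-(methoxymethoxy)benzaldehyde | O=Cc1cc(O)c(OCOC)c(O)c1 | intermediate
9 | 3,5-bis(benzyloxy)-4-(methoxymethoxy)benzaldehyde | O=Cc1cc(OCc9ccccc9)c(OCOC)c(OCc9ccccc9)c1 | intermediate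
10 | 3,5-bis(benzyloxy)-4-(methoxymethoxy)phenyl formate | O=COc1cc(OCc9ccccc9)c(OCOC)c(OCc9ccccc9)c1 | intermediate
11 | 3,5-bis(benzyloxy)-4-(methoxymethoxy)phenol | Oc1cc(OCc9ccccc9)c(OCOC)c(OCc9ccccc9)c1 | intermediate
12 | 3,5-bis(benzyloxy)-4-(methoxymethoxy)phenyl trifluoromethanesulfonate | FC(F)(F)S(=O)(=O)Oc1cc(OCc9ccccc9)c(OCOC)c(OCc9ccccc9)c1 | intermediate
13 | 1,3-bis(benzyloxy)-2-(methoxymethoxy)-5-[2,4,6-tris(benzyloxy)phenoxy]benzene | c1(OCc9ccccc9)cc(OCc9ccccc9)cc(OCc9ccccc9)c1Oc1cc(OCc9ccccc9)c(c(OCc9ccccc9)c1)OCOC | intermediate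
14 | 2,6-bis(benzyloxy)-4-[2,4,6-tris(benzyloxy)phenoxy]phenol | c1(OCc9ccccc9)cc(OCc9ccccc9)cc(OCc9ccccc9)c1Oc1cc(OCc9ccccc9)c(c(OCc9ccccc9)c1)O | intermediate
15 | trichloroethylene | ClC=C(Cl)Cl | starting material
16 | 1,3-bis(benzyloxy)-2-{[(E)-1,2-dichloroethenyl]oxy}-5-[2,4,6-tris(benzyloxy)phenoxy]benzene | c1(OCc9ccccc9)cc(OCc9ccccc9)cc(OCc9ccccc9)c1Oc1cc(OCc9ccccc9)c(c(OCc9ccccc9)c1)O/C(Cl)=C\Cl | intermediate
17 | 1,3-bis(benzyloxy)-2-[(chloroethynyl)oxy]-5-[2,4,6-tris(benzyloxy)phenoxy]benzene | c1(OCc9ccccc9)cc(OCc9ccccc9)cc(OCc9ccccc9)c1Oc1cc(OCc9ccccc9)c(c(OCc9ccccc9)c1)OC#CCl | intermediate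
18 | lithium 2-{2,6-bis(benzyloxy)-4-[2,4,6-tris(benzyloxy)phenoxy]phenoxy}ethynide | c1(OCc9ccccc9)cc(OCc9ccccc9)cc(OCc9ccccc9)c1Oc1cc(OCc9ccccc9)c(c(OCc9ccccc9)c1)OC#C[Li] | intermediate
19 | 2,3-bis(benzyloxy)-4-({2,6-bis(benzyloxy)-4-[2,4,6-tris(benzyloxy)phenoxy]phenoxy}ethynyl)-4-hydroxycyclobut-2-en-1-one (racemic) | c1(OCc9ccccc9)cc(OCc9ccccc9)cc(OCc9ccccc9)c1Oc1cc(OCc9ccccc9)c(c(OCc9ccccc9)c1)OC#CC1(O)C(OCc9ccccc9)=C(OCc9ccccc9)C1=O | intermediate
20 | 2,3-bis(benzyloxy)-4-[(Z)-2-{2,6-bis(benzyloxy)-4-[2,4,6-tris(benzyloxy)phenoxy]phenoxy}ethenyl]-4-hydroxycyclobut-2-en-1-one (racemic) | c1(OCc9ccccc9)cc(OCc9ccccc9)cc(OCc9ccccc9)c1Oc1cc(OCc9ccccc9)c(c(OCc9ccccc9)c1)O/C=C\C1(O)C(OCc9ccccc9)=C(OCc9ccccc9)C1=O | intermediate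
21 | (3Z,5Z)-2,3-bis(benzyloxy)-6-{2,6-bis(benzyloxy)-4-[2,4,6-tris(benzyloxy)phenoxy]phenoxy}-4-hydroxyhexa-1,3,5-trien-1-one (dienylketene) | c1(OCc9ccccc9)cc(OCc9ccccc9)cc(OCc9ccccc9)c1Oc1cc(OCc9ccccc9)c(c(OCc9ccccc9)c1)O/C=C\C(O)=C(OCc9ccccc9)/C(OCc9ccccc9)=C=O | intermediate
22 | 2,3-bis(benzyloxy)-6-{2,6-bis(benzyloxy)-4-[2,4,6-tris(benzyloxy)phenoxy]phenoxy}-4-hydroxycyclohexa-2,4-dien-1-one (racemic) | c1(OCc9ccccc9)cc(OCc9ccccc9)cc(OCc9ccccc9)c1Oc1cc(OCc9ccccc9)c(c(OCc9ccccc9)c1)OC1C=C(O)C(OCc9ccccc9)=C(OCc9ccccc9)C1=O | intermediate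
23 | 2,3-bis(benzyloxy)-5-{2,6-bis(benzyloxy)-4-[2,4,6-tris(benzyloxy)phenoxy]phenoxy}benzene-1,4-diol (Bn-[A–B–C] hydroquinone) | c1(OCc9ccccc9)cc(OCc9ccccc9)cc(OCc9ccccc9)c1Oc1cc(OCc9ccccc9)c(c(OCc9ccccc9)c1)Oc1cc(O)c(OCc9ccccc9)c(OCc9ccccc9)c1O | intermediate
24 | 2,3,4-tris(benzyloxy)-6-{2,6-bis(benzyloxy)-4-[2,4,6-tris(benzyloxy)phenoxy]phenoxy}phenol (Bn-[A–B–C] phenol) | c1(OCc9ccccc9)cc(OCc9ccccc9)cc(OCc9ccccc9)c1Oc1cc(OCc9ccccc9)c(c(OCc9ccccc9)c1)Oc1cc(OCc9ccccc9)c(OCc9ccccc9)c(OCc9ccccc9)c1O | intermediate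
25 | Bn-[A–B–C–D] methoxymethyl ether (OMOM on ring D C4) | c1(OCc9ccccc9)cc(OCc9ccccc9)cc(OCc9ccccc9)c1Oc1cc(OCc9ccccc9)c(c(OCc9ccccc9)c1)Oc1cc(OCc9ccccc9)c(OCc9ccccc9)c(OCc9ccccc9)c1Oc1cc(OCc9ccccc9)c(c(OCc9ccccc9)c1)OCOC | intermediate
26 | Bn-[A–B–C–D] phenol (free OH on ring D C4) | c1(OCc9ccccc9)cc(OCc9ccccc9)cc(OCc9ccccc9)c1Oc1cc(OCc9ccccc9)c(c(OCc9ccccc9)c1)Oc1cc(OCc9ccccc9)c(OCc9ccccc9)c(OCc9ccccc9)c1Oc1cc(OCc9ccccc9)c(c(OCc9ccccc9)c1)O | intermediate
27 | Bn-[A–B–C–D] (E)-1,2-dichlorovinyl ether (on O4 of ring D) | c1(OCc9ccccc9)cc(OCc9ccccc9)cc(OCc9ccccc9)c1Oc1cc(OCc9ccccc9)c(c(OCc9ccccc9)c1)Oc1cc(OCc9ccccc9)c(OCc9ccccc9)c(OCc9ccccc9)c1Oc1cc(OCc9ccccc9)c(c(OCc9ccccc9)c1)O/C(Cl)=C\Cl | intermediate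
28 | Bn-[A–B–C–D] chloroethynyl ether (Cl–C≡C–O on ring D C4) | c1(OCc9ccccc9)cc(OCc9ccccc9)cc(OCc9ccccc9)c1Oc1cc(OCc9ccccc9)c(c(OCc9ccccc9)c1)Oc1cc(OCc9ccccc9)c(OCc9ccccc9)c(OCc9ccccc9)c1Oc1cc(OCc9ccccc9)c(c(OCc9ccccc9)c1)OC#CCl | intermediate
29 | lithium acetylide of the tetramer (Li–C≡C–O on ring D C4) | c1(OCc9ccccc9)cc(OCc9ccccc9)cc(OCc9ccccc9)c1Oc1cc(OCc9ccccc9)c(c(OCc9ccccc9)c1)Oc1cc(OCc9ccccc9)c(OCc9ccccc9)c(OCc9ccccc9)c1Oc1cc(OCc9ccccc9)c(c(OCc9ccccc9)c1)OC#C[Li] | intermediate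
30 | 2,3-bis(benzyloxy)-4-hydroxy-4-[(Bn-[A–B–C–D]-oxy)ethynyl]cyclobut-2-en-1-one (racemic) | c1(OCc9ccccc9)cc(OCc9ccccc9)cc(OCc9ccccc9)c1Oc1cc(OCc9ccccc9)c(c(OCc9ccccc9)c1)Oc1cc(OCc9ccccc9)c(OCc9ccccc9)c(OCc9ccccc9)c1Oc1cc(OCc9ccccc9)c(c(OCc9ccccc9)c1)OC#CC1(O)C(OCc9ccccc9)=C(OCc9ccccc9)C1=O | intermediate
31 | 2,3-bis(benzyloxy)-4-hydroxy-4-[(Z)-2-(Bn-[A–B–C–D]-oxy)ethenyl]cyclobut-2-en-1-one (racemic) | c1(OCc9ccccc9)cc(OCc9ccccc9)cc(OCc9ccccc9)c1Oc1cc(OCc9ccccc9)c(c(OCc9ccccc9)c1)Oc1cc(OCc9ccccc9)c(OCc9ccccc9)c(OCc9ccccc9)c1Oc1cc(OCc9ccccc9)c(c(OCc9ccccc9)c1)O/C=C\C1(O)C(OCc9ccccc9)=C(OCc9ccccc9)C1=O | intermediate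
32 | (3Z,5Z)-dienylketene leading to ring E (6-(Bn-[A–B–C–D]-oxy)-2,3-bis(benzyloxy)-4-hydroxyhexa-1,3,5-trien-1-one) | c1(OCc9ccccc9)cc(OCc9ccccc9)cc(OCc9ccccc9)c1Oc1cc(OCc9ccccc9)c(c(OCc9ccccc9)c1)Oc1cc(OCc9ccccc9)c(OCc9ccccc9)c(OCc9ccccc9)c1Oc1cc(OCc9ccccc9)c(c(OCc9ccccc9)c1)O/C=C\C(O)=C(OCc9ccccc9)/C(OCc9ccccc9)=C=O | intermediate
33 | cyclohexadienone leading to ring E (6-(Bn-[A–B–C–D]-oxy)-2,3-bis(benzyloxy)-4-hydroxycyclohexa-2,4-dien-1-one, racemic) | c1(OCc9ccccc9)cc(OCc9ccccc9)cc(OCc9ccccc9)c1Oc1cc(OCc9ccccc9)c(c(OCc9ccccc9)c1)Oc1cc(OCc9ccccc9)c(OCc9ccccc9)c(OCc9ccccc9)c1Oc1cc(OCc9ccccc9)c(c(OCc9ccccc9)c1)OC1C=C(O)C(OCc9ccccc9)=C(OCc9ccccc9)C1=O | intermediate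
34 | Bn-[A–B–C–D–E] hydroquinone (free OH on ring E C2 and C5) | c1(OCc9ccccc9)cc(OCc9ccccc9)cc(OCc9ccccc9)c1Oc1cc(OCc9ccccc9)c(c(OCc9ccccc9)c1)Oc1cc(OCc9ccccc9)c(OCc9ccccc9)c(OCc9ccccc9)c1Oc1cc(OCc9ccccc9)c(c(OCc9ccccc9)c1)Oc1cc(O)c(OCc9ccccc9)c(OCc9ccccc9)c1O | intermediate
35 | Bn-[A–B–C–D–E] phenol (free OH on ring E C2) | c1(OCc9ccccc9)cc(OCc9ccccc9)cc(OCc9ccccc9)c1Oc1cc(OCc9ccccc9)c(c(OCc9ccccc9)c1)Oc1cc(OCc9ccccc9)c(OCc9ccccc9)c(OCc9ccccc9)c1Oc1cc(OCc9ccccc9)c(c(OCc9ccccc9)c1)Oc1cc(OCc9ccccc9)c(OCc9ccccc9)c(OCc9ccccc9)c1O | intermediate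
36 | Bn-[A–B–C–D–E–F] methoxymethyl ether (OMOM on ring F C4) | c1(OCc9ccccc9)cc(OCc9ccccc9)cc(OCc9ccccc9)c1Oc1cc(OCc9ccccc9)c(c(OCc9ccccc9)c1)Oc1cc(OCc9ccccc9)c(OCc9ccccc9)c(OCc9ccccc9)c1Oc1cc(OCc9ccccc9)c(c(OCc9ccccc9)c1)Oc1cc(OCc9ccccc9)c(OCc9ccccc9)c(OCc9ccccc9)c1Oc1cc(OCc9ccccc9)c(c(OCc9ccccc9)c1)OCOC | intermediate
37 | Bn-[A–B–C–D–E–F] phenol (free OH on ring F C4) | c1(OCc9ccccc9)cc(OCc9ccccc9)cc(OCc9ccccc9)c1Oc1cc(OCc9ccccc9)c(c(OCc9ccccc9)c1)Oc1cc(OCc9ccccc9)c(OCc9ccccc9)c(OCc9ccccc9)c1Oc1cc(OCc9ccccc9)c(c(OCc9ccccc9)c1)Oc1cc(OCc9ccccc9)c(OCc9ccccc9)c(OCc9ccccc9)c1Oc1cc(OCc9ccccc9)c(c(OCc9ccccc9)c1)O | intermediate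
38 | Bn-[A–B–C–D–E–F] (E)-1,2-dichlorovinyl ether (on O4 of ring F) | c1(OCc9ccccc9)cc(OCc9ccccc9)cc(OCc9ccccc9)c1Oc1cc(OCc9ccccc9)c(c(OCc9ccccc9)c1)Oc1cc(OCc9ccccc9)c(OCc9ccccc9)c(OCc9ccccc9)c1Oc1cc(OCc9ccccc9)c(c(OCc9ccccc9)c1)Oc1cc(OCc9ccccc9)c(OCc9ccccc9)c(OCc9ccccc9)c1Oc1cc(OCc9ccccc9)c(c(OCc9ccccc9)c1)O/C(Cl)=C\Cl | intermediate
39 | Bn-[A–B–C–D–E–F] chloroethynyl ether (Cl–C≡C–O on ring F C4) | c1(OCc9ccccc9)cc(OCc9ccccc9)cc(OCc9ccccc9)c1Oc1cc(OCc9ccccc9)c(c(OCc9ccccc9)c1)Oc1cc(OCc9ccccc9)c(OCc9ccccc9)c(OCc9ccccc9)c1Oc1cc(OCc9ccccc9)c(c(OCc9ccccc9)c1)Oc1cc(OCc9ccccc9)c(OCc9ccccc9)c(OCc9ccccc9)c1Oc1cc(OCc9ccccc9)c(c(OCc9ccccc9)c1)OC#CCl | intermediate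
40 | lithium acetylide of the hexamer (Li–C≡C–O on ring F C4) | c1(OCc9ccccc9)cc(OCc9ccccc9)cc(OCc9ccccc9)c1Oc1cc(OCc9ccccc9)c(c(OCc9ccccc9)c1)Oc1cc(OCc9ccccc9)c(OCc9ccccc9)c(OCc9ccccc9)c1Oc1cc(OCc9ccccc9)c(c(OCc9ccccc9)c1)Oc1cc(OCc9ccccc9)c(OCc9ccccc9)c(OCc9ccccc9)c1Oc1cc(OCc9ccccc9)c(c(OCc9ccccc9)c1)OC#C[Li] | intermediate
41 | 2,3-bis(benzyloxy)-4-hydroxy-4-[(Bn-[A–B–C–D–E–F]-oxy)ethynyl]cyclobut-2-en-1-one (racemic) | c1(OCc9ccccc9)cc(OCc9ccccc9)cc(OCc9ccccc9)c1Oc1cc(OCc9ccccc9)c(c(OCc9ccccc9)c1)Oc1cc(OCc9ccccc9)c(OCc9ccccc9)c(OCc9ccccc9)c1Oc1cc(OCc9ccccc9)c(c(OCc9ccccc9)c1)Oc1cc(OCc9ccccc9)c(OCc9ccccc9)c(OCc9ccccc9)c1Oc1cc(OCc9ccccc9)c(c(OCc9ccccc9)c1)OC#CC1(O)C(OCc9ccccc9)=C(OCc9ccccc9)C1=O | intermediate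
42 | 2,3-bis(benzyloxy)-4-hydroxy-4-[(Z)-2-(Bn-[A–B–C–D–E–F]-oxy)ethenyl]cyclobut-2-en-1-one (racemic) | c1(OCc9ccccc9)cc(OCc9ccccc9)cc(OCc9ccccc9)c1Oc1cc(OCc9ccccc9)c(c(OCc9ccccc9)c1)Oc1cc(OCc9ccccc9)c(OCc9ccccc9)c(OCc9ccccc9)c1Oc1cc(OCc9ccccc9)c(c(OCc9ccccc9)c1)Oc1cc(OCc9ccccc9)c(OCc9ccccc9)c(OCc9ccccc9)c1Oc1cc(OCc9ccccc9)c(c(OCc9ccccc9)c1)O/C=C\C1(O)C(OCc9ccccc9)=C(OCc9ccccc9)C1=O | intermediate
43 | (3Z,5Z)-dienylketene leading to ring G (6-(Bn-[A–B–C–D–E–F]-oxy)-2,3-bis(benzyloxy)-4-hydroxyhexa-1,3,5-trien-1-one) | c1(OCc9ccccc9)cc(OCc9ccccc9)cc(OCc9ccccc9)c1Oc1cc(OCc9ccccc9)c(c(OCc9ccccc9)c1)Oc1cc(OCc9ccccc9)c(OCc9ccccc9)c(OCc9ccccc9)c1Oc1cc(OCc9ccccc9)c(c(OCc9ccccc9)c1)Oc1cc(OCc9ccccc9)c(OCc9ccccc9)c(OCc9ccccc9)c1Oc1cc(OCc9ccccc9)c(c(OCc9ccccc9)c1)O/C=C\C(O)=C(OCc9ccccc9)/C(OCc9ccccc9)=C=O | intermediate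
44 | cyclohexadienone leading to ring G (6-(Bn-[A–B–C–D–E–F]-oxy)-2,3-bis(benzyloxy)-4-hydroxycyclohexa-2,4-dien-1-one, racemic) | c1(OCc9ccccc9)cc(OCc9ccccc9)cc(OCc9ccccc9)c1Oc1cc(OCc9ccccc9)c(c(OCc9ccccc9)c1)Oc1cc(OCc9ccccc9)c(OCc9ccccc9)c(OCc9ccccc9)c1Oc1cc(OCc9ccccc9)c(c(OCc9ccccc9)c1)Oc1cc(OCc9ccccc9)c(OCc9ccccc9)c(OCc9ccccc9)c1Oc1cc(OCc9ccccc9)c(c(OCc9ccccc9)c1)OC1C=C(O)C(OCc9ccccc9)=C(OCc9ccccc9)C1=O | intermediate
45 | Bn-[A–B–C–D–E–F–G] hydroquinone (free OH on ring G C2 and C5) | c1(OCc9ccccc9)cc(OCc9ccccc9)cc(OCc9ccccc9)c1Oc1cc(OCc9ccccc9)c(c(OCc9ccccc9)c1)Oc1cc(OCc9ccccc9)c(OCc9ccccc9)c(OCc9ccccc9)c1Oc1cc(OCc9ccccc9)c(c(OCc9ccccc9)c1)Oc1cc(OCc9ccccc9)c(OCc9ccccc9)c(OCc9ccccc9)c1Oc1cc(OCc9ccccc9)c(c(OCc9ccccc9)c1)Oc1cc(O)c(OCc9ccccc9)c(OCc9ccccc9)c1O | intermediate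
46 | Bn-[A–B–C–D–E–F–G] phenol (free OH on ring G C2) | c1(OCc9ccccc9)cc(OCc9ccccc9)cc(OCc9ccccc9)c1Oc1cc(OCc9ccccc9)c(c(OCc9ccccc9)c1)Oc1cc(OCc9ccccc9)c(OCc9ccccc9)c(OCc9ccccc9)c1Oc1cc(OCc9ccccc9)c(c(OCc9ccccc9)c1)Oc1cc(OCc9ccccc9)c(OCc9ccccc9)c(OCc9ccccc9)c1Oc1cc(OCc9ccccc9)c(c(OCc9ccccc9)c1)Oc1cc(OCc9ccccc9)c(OCc9ccccc9)c(OCc9ccccc9)c1O | intermediate
47 | Bn-[A–B–C–D–E–F–G–H] methoxymethyl ether (OMOM on ring H C4) | c1(OCc9ccccc9)cc(OCc9ccccc9)cc(OCc9ccccc9)c1Oc1cc(OCc9ccccc9)c(c(OCc9ccccc9)c1)Oc1cc(OCc9ccccc9)c(OCc9ccccc9)c(OCc9ccccc9)c1Oc1cc(OCc9ccccc9)c(c(OCc9ccccc9)c1)Oc1cc(OCc9ccccc9)c(OCc9ccccc9)c(OCc9ccccc9)c1Oc1cc(OCc9ccccc9)c(c(OCc9ccccc9)c1)Oc1cc(OCc9ccccc9)c(OCc9ccccc9)c(OCc9ccccc9)c1Oc1cc(OCc9ccccc9)c(c(OCc9ccccc9)c1)OCOC | intermediate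
48 | Bn-[A–B–C–D–E–F–G–H] phenol (free OH on ring H C4) | c1(OCc9ccccc9)cc(OCc9ccccc9)cc(OCc9ccccc9)c1Oc1cc(OCc9ccccc9)c(c(OCc9ccccc9)c1)Oc1cc(OCc9ccccc9)c(OCc9ccccc9)c(OCc9ccccc9)c1Oc1cc(OCc9ccccc9)c(c(OCc9ccccc9)c1)Oc1cc(OCc9ccccc9)c(OCc9ccccc9)c(OCc9ccccc9)c1Oc1cc(OCc9ccccc9)c(c(OCc9ccccc9)c1)Oc1cc(OCc9ccccc9)c(OCc9ccccc9)c(OCc9ccccc9)c1Oc1cc(OCc9ccccc9)c(c(OCc9ccccc9)c1)O | intermediate
49 | Bn-[A–B–C–D–E–F–G–H] (E)-1,2-dichlorovinyl ether (on O4 of ring H) | c1(OCc9ccccc9)cc(OCc9ccccc9)cc(OCc9ccccc9)c1Oc1cc(OCc9ccccc9)c(c(OCc9ccccc9)c1)Oc1cc(OCc9ccccc9)c(OCc9ccccc9)c(OCc9ccccc9)c1Oc1cc(OCc9ccccc9)c(c(OCc9ccccc9)c1)Oc1cc(OCc9ccccc9)c(OCc9ccccc9)c(OCc9ccccc9)c1Oc1cc(OCc9ccccc9)c(c(OCc9ccccc9)c1)Oc1cc(OCc9ccccc9)c(OCc9ccccc9)c(OCc9ccccc9)c1Oc1cc(OCc9ccccc9)c(c(OCc9ccccc9)c1)O/C(Cl)=C\Cl | intermediate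
50 | Bn-[A–B–C–D–E–F–G–H] chloroethynyl ether (Cl–C≡C–O on ring H C4) | c1(OCc9ccccc9)cc(OCc9ccccc9)cc(OCc9ccccc9)c1Oc1cc(OCc9ccccc9)c(c(OCc9ccccc9)c1)Oc1cc(OCc9ccccc9)c(OCc9ccccc9)c(OCc9ccccc9)c1Oc1cc(OCc9ccccc9)c(c(OCc9ccccc9)c1)Oc1cc(OCc9ccccc9)c(OCc9ccccc9)c(OCc9ccccc9)c1Oc1cc(OCc9ccccc9)c(c(OCc9ccccc9)c1)Oc1cc(OCc9ccccc9)c(OCc9ccccc9)c(OCc9ccccc9)c1Oc1cc(OCc9ccccc9)c(c(OCc9ccccc9)c1)OC#CCl | intermediate
51 | lithium acetylide of the octamer (Li–C≡C–O on ring H C4) | c1(OCc9ccccc9)cc(OCc9ccccc9)cc(OCc9ccccc9)c1Oc1cc(OCc9ccccc9)c(c(OCc9ccccc9)c1)Oc1cc(OCc9ccccc9)c(OCc9ccccc9)c(OCc9ccccc9)c1Oc1cc(OCc9ccccc9)c(c(OCc9ccccc9)c1)Oc1cc(OCc9ccccc9)c(OCc9ccccc9)c(OCc9ccccc9)c1Oc1cc(OCc9ccccc9)c(c(OCc9ccccc9)c1)Oc1cc(OCc9ccccc9)c(OCc9ccccc9)c(OCc9ccccc9)c1Oc1cc(OCc9ccccc9)c(c(OCc9ccccc9)c1)OC#C[Li] | intermediate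
52 | 2,3-bis(benzyloxy)-4-hydroxy-4-[(Bn-[A–B–C–D–E–F–G–H]-oxy)ethynyl]cyclobut-2-en-1-one (racemic) | c1(OCc9ccccc9)cc(OCc9ccccc9)cc(OCc9ccccc9)c1Oc1cc(OCc9ccccc9)c(c(OCc9ccccc9)c1)Oc1cc(OCc9ccccc9)c(OCc9ccccc9)c(OCc9ccccc9)c1Oc1cc(OCc9ccccc9)c(c(OCc9ccccc9)c1)Oc1cc(OCc9ccccc9)c(OCc9ccccc9)c(OCc9ccccc9)c1Oc1cc(OCc9ccccc9)c(c(OCc9ccccc9)c1)Oc1cc(OCc9ccccc9)c(OCc9ccccc9)c(OCc9ccccc9)c1Oc1cc(OCc9ccccc9)c(c(OCc9ccccc9)c1)OC#CC1(O)C(OCc9ccccc9)=C(OCc9ccccc9)C1=O | intermediate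
53 | 2,3-bis(benzyloxy)-4-hydroxy-4-[(Z)-2-(Bn-[A–B–C–D–E–F–G–H]-oxy)ethenyl]cyclobut-2-en-1-one (racemic) | c1(OCc9ccccc9)cc(OCc9ccccc9)cc(OCc9ccccc9)c1Oc1cc(OCc9ccccc9)c(c(OCc9ccccc9)c1)Oc1cc(OCc9ccccc9)c(OCc9ccccc9)c(OCc9ccccc9)c1Oc1cc(OCc9ccccc9)c(c(OCc9ccccc9)c1)Oc1cc(OCc9ccccc9)c(OCc9ccccc9)c(OCc9ccccc9)c1Oc1cc(OCc9ccccc9)c(c(OCc9ccccc9)c1)Oc1cc(OCc9ccccc9)c(OCc9ccccc9)c(OCc9ccccc9)c1Oc1cc(OCc9ccccc9)c(c(OCc9ccccc9)c1)O/C=C\C1(O)C(OCc9ccccc9)=C(OCc9ccccc9)C1=O | intermediate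
54 | (3Z,5Z)-dienylketene leading to ring I (6-(Bn-[A–B–C–D–E–F–G–H]-oxy)-2,3-bis(benzyloxy)-4-hydroxyhexa-1,3,5-trien-1-one) | c1(OCc9ccccc9)cc(OCc9ccccc9)cc(OCc9ccccc9)c1Oc1cc(OCc9ccccc9)c(c(OCc9ccccc9)c1)Oc1cc(OCc9ccccc9)c(OCc9ccccc9)c(OCc9ccccc9)c1Oc1cc(OCc9ccccc9)c(c(OCc9ccccc9)c1)Oc1cc(OCc9ccccc9)c(OCc9ccccc9)c(OCc9ccccc9)c1Oc1cc(OCc9ccccc9)c(c(OCc9ccccc9)c1)Oc1cc(OCc9ccccc9)c(OCc9ccccc9)c(OCc9ccccc9)c1Oc1cc(OCc9ccccc9)c(c(OCc9ccccc9)c1)O/C=C\C(O)=C(OCc9ccccc9)/C(OCc9ccccc9)=C=O | intermediate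
55 | cyclohexadienone leading to ring I (6-(Bn-[A–B–C–D–E–F–G–H]-oxy)-2,3-bis(benzyloxy)-4-hydroxycyclohexa-2,4-dien-1-one, racemic) | c1(OCc9ccccc9)cc(OCc9ccccc9)cc(OCc9ccccc9)c1Oc1cc(OCc9ccccc9)c(c(OCc9ccccc9)c1)Oc1cc(OCc9ccccc9)c(OCc9ccccc9)c(OCc9ccccc9)c1Oc1cc(OCc9ccccc9)c(c(OCc9ccccc9)c1)Oc1cc(OCc9ccccc9)c(OCc9ccccc9)c(OCc9ccccc9)c1Oc1cc(OCc9ccccc9)c(c(OCc9ccccc9)c1)Oc1cc(OCc9ccccc9)c(OCc9ccccc9)c(OCc9ccccc9)c1Oc1cc(OCc9ccccc9)c(c(OCc9ccccc9)c1)OC1C=C(O)C(OCc9ccccc9)=C(OCc9ccccc9)C1=O | intermediate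
56 | Bn-[A–B–C–D–E–F–G–H–I] hydroquinone (free OH on ring I C2 and C5) | c1(OCc9ccccc9)cc(OCc9ccccc9)cc(OCc9ccccc9)c1Oc1cc(OCc9ccccc9)c(c(OCc9ccccc9)c1)Oc1cc(OCc9ccccc9)c(OCc9ccccc9)c(OCc9ccccc9)c1Oc1cc(OCc9ccccc9)c(c(OCc9ccccc9)c1)Oc1cc(OCc9ccccc9)c(OCc9ccccc9)c(OCc9ccccc9)c1Oc1cc(OCc9ccccc9)c(c(OCc9ccccc9)c1)Oc1cc(OCc9ccccc9)c(OCc9ccccc9)c(OCc9ccccc9)c1Oc1cc(OCc9ccccc9)c(c(OCc9ccccc9)c1)Oc1cc(O)c(OCc9ccccc9)c(OCc9ccccc9)c1O | intermediate
57 | Bn-[A–B–C–D–E–F–G–H–I] phenol (free OH on ring I C2) | c1(OCc9ccccc9)cc(OCc9ccccc9)cc(OCc9ccccc9)c1Oc1cc(OCc9ccccc9)c(c(OCc9ccccc9)c1)Oc1cc(OCc9ccccc9)c(OCc9ccccc9)c(OCc9ccccc9)c1Oc1cc(OCc9ccccc9)c(c(OCc9ccccc9)c1)Oc1cc(OCc9ccccc9)c(OCc9ccccc9)c(OCc9ccccc9)c1Oc1cc(OCc9ccccc9)c(c(OCc9ccccc9)c1)Oc1cc(OCc9ccccc9)c(OCc9ccccc9)c(OCc9ccccc9)c1Oc1cc(OCc9ccccc9)c(c(OCc9ccccc9)c1)Oc1cc(OCc9ccccc9)c(OCc9ccccc9)c(OCc9ccccc9)c1O | intermediate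
58 | Bn-[A–B–C–D–E–F–G–H–I–J] methoxymethyl ether (OMOM on ring J C4; twenty-five benzyl ethers) | c1(OCc9ccccc9)cc(OCc9ccccc9)cc(OCc9ccccc9)c1Oc1cc(OCc9ccccc9)c(c(OCc9ccccc9)c1)Oc1cc(OCc9ccccc9)c(OCc9ccccc9)c(OCc9ccccc9)c1Oc1cc(OCc9ccccc9)c(c(OCc9ccccc9)c1)Oc1cc(OCc9ccccc9)c(OCc9ccccc9)c(OCc9ccccc9)c1Oc1cc(OCc9ccccc9)c(c(OCc9ccccc9)c1)Oc1cc(OCc9ccccc9)c(OCc9ccccc9)c(OCc9ccccc9)c1Oc1cc(OCc9ccccc9)c(c(OCc9ccccc9)c1)Oc1cc(OCc9ccccc9)c(OCc9ccccc9)c(OCc9ccccc9)c1Oc1cc(OCc9ccccc9)c(c(OCc9ccccc9)c1)OCOC | intermediate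
59 | Bn-[A–B–C–D–E–F–G–H–I–J] phenol (free OH on ring J C4; twenty-five benzyl ethers) | c1(OCc9ccccc9)cc(OCc9ccccc9)cc(OCc9ccccc9)c1Oc1cc(OCc9ccccc9)c(c(OCc9ccccc9)c1)Oc1cc(OCc9ccccc9)c(OCc9ccccc9)c(OCc9ccccc9)c1Oc1cc(OCc9ccccc9)c(c(OCc9ccccc9)c1)Oc1cc(OCc9ccccc9)c(OCc9ccccc9)c(OCc9ccccc9)c1Oc1cc(OCc9ccccc9)c(c(OCc9ccccc9)c1)Oc1cc(OCc9ccccc9)c(OCc9ccccc9)c(OCc9ccccc9)c1Oc1cc(OCc9ccccc9)c(c(OCc9ccccc9)c1)Oc1cc(OCc9ccccc9)c(OCc9ccccc9)c(OCc9ccccc9)c1Oc1cc(OCc9ccccc9)c(c(OCc9ccccc9)c1)O | intermediate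
60 | target decamer CNP0255890.0 (free A–J polyphenol) | Oc1cc(O)c(Oc2cc(O)c(Oc3cc(O)c(O)c(O)c3Oc3cc(O)c(Oc4cc(O)c(O)c(O)c4Oc4cc(O)c(Oc5cc(O)c(O)c(O)c5Oc5cc(O)c(Oc6cc(O)c(O)c(O)c6Oc6cc(O)c(O)c(O)c6)c(O)c5)c(O)c4)c(O)c3)c(O)c2)c(O)c1 | target

## Step count and risk

Total step count: 38. Longest linear sequence: 35 steps (steps 4 to 7 from 7 to triflate 12, then steps 8 to 38).

Least certain steps:

**Step 13, the key step (repeated as steps 20, 27 and 34).** The most likely failure is diversion of the dienylketene before ring closure. If the inside aryloxy group slows the 6π closure, the ketene can be captured by the hydroxyl or by a second molecule. Any ring opening with the hydroxyl turning inward leads to a furanone. The enol ether may also lose aryloxide on prolonged heating.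
- Fallback: it sets out from alkyne 19 and comes back at 23. Alkyne 19 would be heated in chlorobenzene without prior hydrogenation. This is the alkynyl variant of the same ring expansion: closure of the ynyl ketene to a six-membered diradical and transfer of the hydroxyl hydrogen should give the quinone 5,6-bis(benzyloxy)-2-{2,6-bis(benzyloxy)-4-[2,4,6-tris(benzyloxy)phenoxy]phenoxy}cyclohexa-2,5-diene-1,4-dione F1. Reduction with aqueous Na2S2O4 in EtOAc would give hydroquinone 23.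

**Step 14 (repeated as steps 21, 28 and 35).** The risk is poor discrimination between the two phenolic hydroxyls, because the steric bias toward O5 is opposed by the probably higher acidity of the doubly flanked O2. Double benzylation and oxidation of the hydroquinone to the quinone by traces of air under base would also lower the return.
- Fallback: it sets out from 19 and comes back at 24. The tertiary hydroxyl of 19 would be benzylated with Ag2O and BnBr to give 2,3,4-tris(benzyloxy)-4-({2,6-bis(benzyloxy)-4-[2,4,6-tris(benzyloxy)phenoxy]phenoxy}ethynyl)cyclobut-2-en-1-one F2. Semihydrogenation as in step 12 would give the (Z)-alkenyl ether 2,3,4-tris(benzyloxy)-4-[(Z)-2-{2,6-bis(benzyloxy)-4-[2,4,6-tris(benzyloxy)phenoxy]phenoxy}ethenyl]cyclobut-2-en-1-one F3. Thermolysis as in step 13 turns the ether oxygen on the former carbinol carbon into O5 of ring C, so that 24 with its single free hydroxyl at C2 would form directly.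

**Step 15 (repeated as steps 22, 29 and 36; step 8 is the easier first case).** The phenol oxygen is buried between a benzyloxy group and a 2,6-bis(benzyloxy)aryloxy group, and both partners are electron-rich. Transfer of the phenoxide to palladium and the C–O reductive elimination may therefore be slower than cleavage of the triflate at sulfur by the phenoxide or its reduction to the arene, and this grows worse with chain length.
- Fallback: it sets out from 24, with phenol 11 as the source of the partner, and comes back at 25; the approach changes from a metal-catalysed coupling to the addition of the phenoxide to an aryne. Phenol 11 would be brominated ortho to the hydroxyl with N-bromosuccinimide to 3,5-bis(benzyloxy)-2-bromo-4-(methoxymethoxy)phenol F4. Silylation with hexamethyldisilazane would give [3,5-bis(benzyloxy)-2-bromo-4-(methoxymethoxy)phenoxy]trimethylsilane F5 (not isolated). Bromine–lithium exchange with n-BuLi at −78 °C and the 1,3 shift of silicon from oxygen to carbon would give lithium 3,5-bis(benzyloxy)-4-(methoxymethoxy)-2-(trimethylsilyl)phenoxide F6 (not isolated), and Tf2O would turn it into 3,5-bis(benzyloxy)-4-(methoxymethoxy)-2-(trimethylsilyl)phenyl trifluoromethanesulfonate F7. CsF in MeCN would release 3,5-bis(benzyloxy)-4-(methoxymethoxy)-1,2-didehydrobenzene F8 in the presence of phenol 24, which the fluoride deprotonates. The phenoxide should add to the aryne carbon remote from the neighbouring benzyloxy group, and protonation would give 25.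

**Step 11 (repeated as steps 18, 25 and 32).** n-BuLi may deprotonate the ring hydrogens flanked by two benzyloxy groups or benzylic positions, the chlorine–lithium exchange may be incomplete, the acetylide may lose aryloxide on warming, and a second addition to the squarate is possible.
- Fallback: it sets out from 14 and comes back at 20, so that step 12 is not needed. Phenol 14 would be added to bromoacetylene F9, generated in the flask from 1,2-dibromoethene and Cs2CO3 in DMF; anti addition should give the (Z)-2-bromovinyl ether 1,3-bis(benzyloxy)-2-{[(Z)-2-bromoethenyl]oxy}-5-[2,4,6-tris(benzyloxy)phenoxy]benzene F10. Bromine–lithium exchange with t-BuLi at −78 °C would give [(Z)-2-{2,6-bis(benzyloxy)-4-[2,4,6-tris(benzyloxy)phenoxy]phenoxy}ethenyl]lithium F11, which is not isolated and is held in the Z form by oxygen–lithium coordination. Its addition to squarate 2 would give 20.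

**Step 38.** Hydrogenolysis may stall at partly debenzylated stages, because the substrate changes from lipophilic to very polar and the polyphenol adsorbs on the catalyst. The free product is also oxidised by air during work-up.
- Fallback: it sets out from 59 and comes back at 60, and changes the mechanism from reductive to Lewis-acidic cleavage: BCl3 with pentamethylbenzene as cation scavenger in CH2Cl2 at −78 °C, followed by methanol quench. No new compound is made on the way (F0).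

## Further compounds

F1 | step 13 | 5,6-bis(benzyloxy)-2-{2,6-bis(benzyloxy)-4-[2,4,6-tris(benzyloxy)phenoxy]phenoxy}cyclohexa-2,5-diene-1,4-dione | c1(OCc9ccccc9)cc(OCc9ccccc9)cc(OCc9ccccc9)c1Oc1cc(OCc9ccccc9)c(c(OCc9ccccc9)c1)OC1=CC(=O)C(OCc9ccccc9)=C(OCc9ccccc9)C1=O
F2 | step 14 | 2,3,4-tris(benzyloxy)-4-({2,6-bis(benzyloxy)-4-[2,4,6-tris(benzyloxy)phenoxy]phenoxy}ethynyl)cyclobut-2-en-1-one (racemic) | c1(OCc9ccccc9)cc(OCc9ccccc9)cc(OCc9ccccc9)c1Oc1cc(OCc9ccccc9)c(c(OCc9ccccc9)c1)OC#CC1(OCc9ccccc9)C(OCc9ccccc9)=C(OCc9ccccc9)C1=O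
F3 | step 14 | 2,3,4-tris(benzyloxy)-4-[(Z)-2-{2,6-bis(benzyloxy)-4-[2,4,6-tris(benzyloxy)phenoxy]phenoxy}ethenyl]cyclobut-2-en-1-one (racemic) | c1(OCc9ccccc9)cc(OCc9ccccc9)cc(OCc9ccccc9)c1Oc1cc(OCc9ccccc9)c(c(OCc9ccccc9)c1)O/C=C\C1(OCc9ccccc9)C(OCc9ccccc9)=C(OCc9ccccc9)C1=O
F4 | step 15 | 3,5-bis(benzyloxy)-2-bromo-4-(methoxymethoxy)phenol | Oc1cc(OCc9ccccc9)c(OCOC)c(OCc9ccccc9)c1Br
F5 | step 15 | [3,5-bis(benzyloxy)-2-bromo-4-(methoxymethoxy)phenoxy]trimethylsilane | C[Si](C)(C)Oc1cc(OCc9ccccc9)c(OCOC)c(OCc9ccccc9)c1Br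
F6 | step 15 | lithium 3,5-bis(benzyloxy)-4-(methoxymethoxy)-2-(trimethylsilyl)phenoxide | [Li]Oc1cc(OCc9ccccc9)c(OCOC)c(OCc9ccccc9)c1[Si](C)(C)C
F7 | step 15 | 3,5-bis(benzyloxy)-4-(methoxymethoxy)-2-(trimethylsilyl)phenyl trifluoromethanesulfonate | FC(F)(F)S(=O)(=O)Oc1cc(OCc9ccccc9)c(OCOC)c(OCc9ccccc9)c1[Si](C)(C)C
F8 | step 15 | 3,5-bis(benzyloxy)-4-(methoxymethoxy)-1,2-didehydrobenzene (aryne) | C1#CC(OCc9ccccc9)=C(OCOC)C(OCc9ccccc9)=C1
F9 | step 11 | bromoacetylene | BrC#C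
F10 | step 11 | 1,3-bis(benzyloxy)-2-{[(Z)-2-bromoethenyl]oxy}-5-[2,4,6-tris(benzyloxy)phenoxy]benzene | Br/C=C\Oc1c(OCc9ccccc9)cc(Oc2c(OCc9ccccc9)cc(OCc9ccccc9)cc2OCc9ccccc9)cc1OCc9ccccc9
F11 | step 11 | [(Z)-2-{2,6-bis(benzyloxy)-4-[2,4,6-tris(benzyloxy)phenoxy]phenoxy}ethenyl]lithium | [Li]/C=C\Oc1c(OCc9ccccc9)cc(Oc2c(OCc9ccccc9)cc(OCc9ccccc9)cc2OCc9ccccc9)cc1OCc9ccccc9
F0 | step 38 | none | none
A1 | alternative 1 | methyl 3,5-bis(benzyloxy)-4-{[3,4,5-tris(benzyloxy)-2-{[3,4,5-tris(benzyloxy)benzoyl]oxy}benzoyl]oxy}benzoate (didepside of rings H, I, J) | COC(=O)c1cc(OCc9ccccc9)c(OC(=O)c2cc(OCc9ccccc9)c(OCc9ccccc9)c(OCc9ccccc9)c2OC(=O)c2cc(OCc9ccccc9)c(OCc9ccccc9)c(OCc9ccccc9)c2)c(OCc9ccccc9)c1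
A2 | alternative 1 | methyl 3,5-bis(benzyloxy)-4-{3,4,5-tris(benzyloxy)-2-[3,4,5-tris(benzyloxy)phenoxy]phenoxy}benzoate (H–I–J trimer ether) | COC(=O)c1cc(OCc9ccccc9)c(Oc2cc(OCc9ccccc9)c(OCc9ccccc9)c(OCc9ccccc9)c2Oc2cc(OCc9ccccc9)c(OCc9ccccc9)c(OCc9ccccc9)c2)c(OCc9ccccc9)c1
A3 | alternative 2 | octadecaformyl decamer (formyl on C2 and C6 of ring A and on C3 and C5 of rings B to I; eight benzyl ethers) | O=Cc1cc(OCc9ccccc9)cc(C=O)c1Oc2cc(C=O)c(Oc3cc(C=O)c(OCc9ccccc9)c(C=O)c3Oc3cc(C=O)c(Oc4cc(C=O)c(OCc9ccccc9)c(C=O)c4Oc4cc(C=O)c(Oc5cc(C=O)c(OCc9ccccc9)c(C=O)c5Oc5cc(C=O)c(Oc6cc(C=O)c(OCc9ccccc9)c(C=O)c6Oc6cc(OCc9ccccc9)c(OCc9ccccc9)c(OCc9ccccc9)c6)c(C=O)c5)c(C=O)c4)c(C=O)c3)c(C=O)c2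
A4 | alternative 2 | octadeca-formate decamer with eight benzyl ethers | O=COc1cc(OCc9ccccc9)cc(OC=O)c1Oc2cc(OC=O)c(Oc3cc(OC=O)c(OCc9ccccc9)c(OC=O)c3Oc3cc(OC=O)c(Oc4cc(OC=O)c(OCc9ccccc9)c(OC=O)c4Oc4cc(OC=O)c(Oc5cc(OC=O)c(OCc9ccccc9)c(OC=O)c5Oc5cc(OC=O)c(Oc6cc(OC=O)c(OCc9ccccc9)c(OC=O)c6Oc6cc(OCc9ccccc9)c(OCc9ccccc9)c(OCc9ccccc9)c6)c(OC=O)c5)c(OC=O)c4)c(OC=O)c3)c(OC=O)c2
A5 | alternative 3 | methyl 6-{3,5-bis(benzyloxy)-4-[3,4,5-tris(benzyloxy)-2-(methoxymethoxy)phenoxy]phenoxy}-3,5-dioxohexanoate | COC(=O)CC(=O)CC(=O)COc2cc(OCc9ccccc9)c(Oc3cc(OCc9ccccc9)c(OCc9ccccc9)c(OCc9ccccc9)c3OCOC)c(OCc9ccccc9)c2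
A6 | alternative 3 | 2-{3,5-bis(benzyloxy)-4-[3,4,5-tris(benzyloxy)-2-(methoxymethoxy)phenoxy]phenoxy}benzene-1,3,5-triol (A–B–C trimer with free ring A) | Oc1cc(O)c(Oc2cc(OCc9ccccc9)c(Oc3cc(OCc9ccccc9)c(OCc9ccccc9)c(OCc9ccccc9)c3OCOC)c(OCc9ccccc9)c2)c(O)c1
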